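A small charge of free catalyst, 0.5 mol% on 0.93 M of substrate, is to be read after 8.0 min at two temperatures, in ash and in cedar.

the same everywhere: substrate 0.93 M
- autumn: free catalyst 0.25 mol%; temperature 115 °C; run made earlier
- winter: free catalyst 1 mol%; temperature 126 °C; run made earlier
- ash: free catalyst 0.5 mol%; temperature 110 °C; time 8.0 min
- cedar: free catalyst 0.5 mol%; temperature 130 °C; time 8.0 min

| run | time / min | side product / % | catalyst intermediate B / % | target / % | catalyst intermediate A / % | substrate / % |
|---|---|---|---|---|---|---|
| autumn | 0.833 | 0 | 1.4 | 2.7 | 0.2 | 95.8 |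
| autumn | 1.33 | 1.3 | 0 | 5.4 | 0 | 95.3 |
| autumn | 2.00 | 0.2 | 0.4 | 7.0 | 0 | 92.4 |
| autumn | 4.00 | 2.1 | 0.5 | 12.8 | 0.3 | 85.9 |
| autumn | 6.00 | 4.7 | 0 | 16.7 | 0.8 | 78.6 |
| autumn | 10.0 | 11.3 | 0.6 | 21.4 | 0 | 67.5 |
| winter | 0.417 | 0.1 | 0.5 | 10.3 | 0.3 | 89.0 |
| winter | 0.667 | 1.1 | 0.7 | 16.8 | 0.6 | 82.8 |
| winter | 0.833 | 1.2 | 0.1 | 20.2 | 0 | 79.3 |
| winter | 2.00 | 4.8 | 0.1 | 35.4 | 0.5 | 59.5 |
| winter | 2.50 | 7.3 | 0 | 39.8 | 0.4 | 51.8 |
| winter | 5.00 | 15.8 | 0 | 54.8 | 0 | 29.9 |

(scatter of a reading: 0.5 percentage points)

- percent here means substrate units held: one side product counts as two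

* which of these there is most of at the end, counted by the substrate in it, ash (catalyst intermediate A / target / catalyst intermediate B / side product / substrate)
* which of these there is most of at the end, counted by the substrate in it, cedar (catalyst intermediate A / target / catalyst intermediate B / side product / substrate)
* the largest of these amounts at the end, in percent of the substrate charged, ash
* the largest of these amounts at the end, in percent of the substrate charged, cedar

Minutes of the meeting. The kineticist took each earlier run's last reading and worked out an apparent, pseudo-first-order constant of substrate: the logarithm of charged over left, divided by time. She then scaled it to the new loading, assuming rate goes with catalyst, which gives 0.0786 min⁻¹ for autumn and 0.121 min⁻¹ for winter. She conceded that winter's unscaled constant falls from 0.279 min⁻¹ at its first reading to 0.241 min⁻¹ at its last, but argued that a constant taken to the end carries that slowing inside it. Placing the two runs on a logarithmic line in temperature, she gave ash 0.0647 min⁻¹ and cedar a flask loss constant, the scaled end-of-run constant at the flask's own temperature, of 0.141 min⁻¹. So ash keeps 59.6% of its substrate and cedar 32.4%.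

A colleague joined this to the other end of the balance. Ash keeps more than half, so substrate leads there. In cedar, target and side product share the rest, so target leads while side product stays below an equal split of that rest, 33.8%. He scaled winter's last side product by time, since winter ended near cedar's substrate, and got 25.3% and target 42.3%. He called that side product low, cedar being hotter.

The forecaster tabled substrate at 61% for ash and target at 43% for cedar, expecting “stronger slowing and faster side reaction” in cedar.

The flasks gave substrate at 58.3% in ash and target at 41.6% in cedar, so the forecast held within its margins.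

    substrate + free catalyst ⇌ catalyst intermediate A (K = 1.80 L mol⁻¹, k = 0.620 L mol⁻¹ s⁻¹, Ea = 42.0 kJ mol⁻¹, ΔH = −30.0 kJ mol⁻¹)
    catalyst intermediate A → catalyst intermediate B (k = 0.920 s⁻¹, Ea = 95.0 kJ mol⁻¹)
    catalyst intermediate B → free catalyst + target (k = 0.930 s⁻¹, Ea = 86.0 kJ mol⁻¹)
    substrate + target → side product (k = 6.90 × 10⁻⁴ L mol⁻¹ s⁻¹, Ea = 68.0 kJ mol⁻¹)
    free catalyst ⇌ dormant form (K = 2.20, k = 0.00180 s⁻¹, Ea = 126 kJ mol⁻¹, ΔH = −29.0 kJ mol⁻¹)
    (constants at 110 °C)

In cedar, side product reached 26.1%, below the line of 33.8%, with substrate at 32.3%. For the forecast's cedar choice to fail, that order must change, and a shorter time does it. Take the neighbouring flask, cedar stopped at 3.0 min, all amounts and the temperature held. The same constant leaves 65.5% of substrate, above half, so substrate should lead. That flask holds target 26.3%, side product 8.12% and substrate on top at 65.5%.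

Readings and results stem from a simulated flask from invented constants; scatter was added.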